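**Strategy.** The route rests on cutting the 1,2,3‑trimethylcyclohexene ring (C1′ quaternary, C2′ CHMe, C3′=C4′, C5′H2, C6′H2) at C5′–C6′ and C2′–C3′. One Knoevenagel–Michael–aldol cascade joins formaldehyde (C6′), a 3‑oxopentanoate (C3′–C5′) and 2‑methylacetoacetate (C1′, C2′) into a cyclohexenone ester. It makes C5′–C6′, C1′–C6′ and C2′=C3′ and exploits the 1,5‑dicarbonyl relationship latent between C2′ and C4′. C1′ is left racemic on purpose. A CBS reduction and reductive transposition set C2′, a decarboxylative radical alkynylation resets C1′ under control of C2′, and a copper‑catalysed benzopyrylium alkynylation sets chromene C2 while joining both halves.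

Key step: step 1

Remark: 2 and 15 are taken as catalogue compounds, and the ligand enantiomer in step 9 that gives the 2S adduct drawn is assigned by a model run.

Step 1
Reactants: 1 formaldehyde (as paraformaldehyde), 2 tert-butyl 3-oxopentanoate, 3 methyl 2-methyl-3-oxobutanoate
Product: 7 methyl 1,2,3-trimethyl-4-oxocyclohex-2-ene-1-carboxylate (racemic), via methylidene keto ester 4 (not isolated), via Michael adduct 5 (not isolated), via diketone 6 (not isolated)
Conditions: (CH2O)n, piperidine (10 mol %), EtOH, 0 → 23 °C, 2 added slowly to excess 3; then CF3CO2H, CH2Cl2, 23 → 40 °C; then pyrrolidine, AcOH, toluene, 110 °C (Dean–Stark)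
Reagents that add atoms: none
Why: Knoevenagel condensation of the active methylene of 2 with formaldehyde gives 4 (C5′=C6′), the enol of 3 adds to it in a Michael reaction (C1′–C6′) to give 5, acid removes the tert-butyl ester with loss of CO2 to give the 1,5-diketone 6, and the pyrrolidine enamine of the ethyl ketone closes the ring by aldol condensation onto the acetyl group (C2′=C3′). The closest known reaction type is the formaldehyde/β-keto ester assembly of Hagemann's ester, that is a Robinson annulation whose vinyl ketone is made in the flask. The ring closes by a 6-(enolendo)-exo-trig aldol addition followed by dehydration. The only stereocentre formed, C1′, is deliberately left racemic because step 5 erases and resets it. The step needs crossed rather than self Michael addition, which should be secured because 3 has a single α-hydrogen and can only act as donor while 2 is kept at low concentration. It also needs the aldol to start from the ethyl ketone, which should be secured because the acetyl group next to the quaternary carbon does not readily form an enamine.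

Step 2
Reactants: 7 methyl 1,2,3-trimethyl-4-oxocyclohex-2-ene-1-carboxylate (racemic)
Product: 8 methyl (1RS,4R)-4-hydroxy-1,2,3-trimethylcyclohex-2-ene-1-carboxylate (both C1 epimers)
Conditions: (S)-Me-CBS (20 mol %), catecholborane, toluene, −78 °C
Reagents that add atoms: none
Why: Corey–Bakshi–Shibata reduction in which the 2-methylalkenyl flank acts as the large group, so the (S)-oxazaborolidine should give the (4R)-carbinol in both C1 epimers by reagent control (C1 is remote), while catecholborane leaves the ester untouched.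

Step 3
Reactants: 8 methyl (1RS,4R)-4-hydroxy-1,2,3-trimethylcyclohex-2-ene-1-carboxylate
Product: 11 methyl (1RS,2R)-1,2,3-trimethylcyclohex-3-ene-1-carboxylate (both C1 epimers), via sulfonylhydrazine 9 (not isolated), via allylic diazene 10 (not isolated)
Conditions: 2-nitrobenzenesulfonylhydrazide (NBSH), PPh3, DEAD, THF, −30 °C; then 23 °C
Reagents that add atoms: none
Why: Reductive 1,3-transposition of an allylic alcohol: Mitsunobu displacement inverts C4, loss of sulfinic acid gives diazene 10, and its retro-ene loss of N2 delivers hydrogen to C2 on the face of the C–N bond, so the C4 carbinol configuration is transcribed into (2R)-C2 while the double bond moves to C3=C4.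

Step 4
Reactants: 11 methyl (1RS,2R)-1,2,3-trimethylcyclohex-3-ene-1-carboxylate
Product: 12 (1RS,2R)-1,2,3-trimethylcyclohex-3-ene-1-carboxylic acid (both C1 epimers)
Conditions: LiOH·H2O, THF/MeOH/H2O, 70 °C; then 1 M HCl
Reagents that add atoms: lithium hydroxide, [Li+].[OH-]
Why: Saponification of a hindered methyl ester (BAc2); neither stereocentre is enolisable, so C2 cannot epimerise.

Step 5
Reactants: 12 (1RS,2R)-1,2,3-trimethylcyclohex-3-ene-1-carboxylic acid
Product: 13 triisopropyl{[(1R,2R)-1,2,3-trimethylcyclohex-3-en-1-yl]ethynyl}silane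
Conditions: TIPS-EBX (1.5 equiv), Ir[dF(CF3)ppy]2(dtbbpy)PF6 (2 mol %), PhCO2Cs, ClCH2CH2Cl, blue LEDs, 23 °C
Reagents that add atoms: TIPS-EBX (1-[(triisopropylsilyl)ethynyl]-1,2-benziodoxol-3(1H)-one), CC(C)[Si](C#CI1OC(=O)c2ccccc12)(C(C)C)C(C)C
Why: Photoredox decarboxylative alkynylation: carboxylate oxidation and loss of CO2 turn both C1 epimers into one planar tertiary radical, which should add to the ethynylbenziodoxolone opposite to the C2 methyl group (held pseudoaxial by allylic 1,2-strain with the C1 and C3 methyl groups), so C1 is set with the alkyne trans to that methyl by substrate control.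

Step 6
Reactants: 13 triisopropyl{[(1R,2R)-1,2,3-trimethylcyclohex-3-en-1-yl]ethynyl}silane
Product: 14 (1R,2R)-1-ethynyl-1,2,3-trimethylcyclohex-3-ene (ring numbered from the quaternary carbon)
Conditions: Bu4NF, THF, 0 °C
Reagents that add atoms: none
Why: Fluoride-induced protodesilylation of the alkynylsilane; the volatile product is carried forward as a solution.

Step 7
Reactants: 15 1-(2-hydroxy-3,4,5,6-tetramethoxyphenyl)ethan-1-one
Product: 17 5,6,7,8-tetramethoxy-2-methyl-4H-chromen-4-one, via diketone 16 (not isolated)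
Conditions: NaH, EtOAc, THF, 65 °C; then conc. HCl, AcOH, 90 °C
Reagents that add atoms: ethyl acetate, CCOC(C)=O
Why: Claisen condensation of the acetophenone enolate with ethyl acetate gives the 1,3-diketone, which cyclodehydrates under acid to the 2-methylchromone (standard chromone synthesis).

Step 8
Reactants: 17 5,6,7,8-tetramethoxy-2-methyl-4H-chromen-4-one
Product: 18 5-hydroxy-6,7,8-trimethoxy-2-methyl-4H-chromen-4-one
Conditions: BCl3 (1.2 equiv), CH2Cl2, −78 → 0 °C; aq. NaHCO3
Reagents that add atoms: none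
Why: Chelation-directed ether cleavage: BCl3 binds between the C4 carbonyl and the peri 5-methoxy oxygen and should remove only that methyl group.

Step 9
Reactants: 18 5-hydroxy-6,7,8-trimethoxy-2-methyl-4H-chromen-4-one, 14 (1R,2R)-1-ethynyl-1,2,3-trimethylcyclohex-3-ene
Product: 21 (2S)-5-hydroxy-6,7,8-trimethoxy-2-methyl-2-{[(1R,2R)-1,2,3-trimethylcyclohex-3-en-1-yl]ethynyl}-2,3-dihydro-4H-chromen-4-one, via benzopyrylium triflate 19 (not isolated), via silyl enol ether 20 (not isolated)
Conditions: tBuMe2SiOTf (2.3 equiv), iPr2NEt, CH2Cl2, 23 °C; then 14, Cu(MeCN)4PF6 (10 mol %), Ph-BOX (12 mol %, enantiomer chosen for the 2S adduct), iPr2NEt, toluene, −40 °C; then Bu4NF, AcOH, THF, 0 °C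
Reagents that add atoms: none
Why: Copper-catalysed enantioselective alkynylation of a benzopyrylium ion: silylation of the phenol and the chromone carbonyl gives 19, the bis(oxazoline)-bound copper acetylide of 14 adds to pyrylium C2 on one face (ligand control sets the tetrasubstituted ether centre), and buffered fluoride releases the chromanone and the phenol.

Step 10
Reactants: 21 (2S)-5-hydroxy-6,7,8-trimethoxy-2-methyl-2-{[(1R,2R)-1,2,3-trimethylcyclohex-3-en-1-yl]ethynyl}-2,3-dihydro-4H-chromen-4-one
Product: 22 (2R)-5-hydroxy-6,7,8-trimethoxy-2-methyl-2-{2-[(1S,2S)-1,2,3-trimethylcyclohex-3-en-1-yl]ethyl}-2,3-dihydro-4H-chromen-4-one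
Conditions: KO2CN=NCO2K (excess, in portions), AcOH, MeOH/THF, 23 °C
Reagents that add atoms: none
Why: Diimide reduction: the alkyne should be taken through the strained cis-alkene to the ethylene bridge, while the trisubstituted ring alkene, the aryl ketone and the phenol do not react with diimide (the descriptors change only through CIP priorities).

Step 11
Reactants: 22 (2R)-5-hydroxy-6,7,8-trimethoxy-2-methyl-2-{2-[(1S,2S)-1,2,3-trimethylcyclohex-3-en-1-yl]ethyl}-2,3-dihydro-4H-chromen-4-one
Product: 24 (2R)-6,7,8-trimethoxy-2-methyl-2-{2-[(1S,2S)-1,2,3-trimethylcyclohex-3-en-1-yl]ethyl}-2H-chromen-5-ol (CNP0185215.2), via chromanol 23 (not isolated)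
Conditions: NaBH4, EtOH/THF, 0 → 23 °C; then PPTS (10 mol %), toluene, 60 °C, dark
Reagents that add atoms: none
Why: Borohydride reduction of the aryl ketone and mild acid-catalysed dehydration of the electron-rich benzylic alcohol should give the 2H-chromene without touching C2, the ring alkene or its stereocentres.

**Compound list**

1 | formaldehyde (used as paraformaldehyde) | C=O | starting material
2 | tert-butyl 3-oxopentanoate | CCC(=O)CC(=O)OC(C)(C)C | starting material
3 | methyl 2-methyl-3-oxobutanoate | COC(=O)C(C)C(C)=O | starting material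
4 | tert-butyl 2-methylidene-3-oxopentanoate | CCC(=O)C(=C)C(=O)OC(C)(C)C | intermediate
5 | 1-tert-butyl 5-methyl 4-acetyl-4-methyl-2-propanoylpentanedioate (stereoisomer mixture) | CCC(=O)C(CC(C)(C(C)=O)C(=O)OC)C(=O)OC(C)(C)C | intermediate
6 | methyl 2-acetyl-2-methyl-5-oxoheptanoate (racemic) | CCC(=O)CCC(C)(C(C)=O)C(=O)OC | intermediate
7 | methyl 1,2,3-trimethyl-4-oxocyclohex-2-ene-1-carboxylate (racemic) | COC(=O)C1(C)CCC(=O)C(C)=C1C | intermediate
8 | methyl (1RS,4R)-4-hydroxy-1,2,3-trimethylcyclohex-2-ene-1-carboxylate | COC(=O)C1(C)CC[C@@H](O)C(C)=C1C | intermediate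
9 | methyl (1RS,4S)-4-[1-(2-nitrobenzenesulfonyl)hydrazin-1-yl]-1,2,3-trimethylcyclohex-2-ene-1-carboxylate | COC(=O)C1(C)CC[C@H](N(N)S(=O)(=O)c2ccccc2[N+](=O)[O-])C(C)=C1C | intermediate
10 | methyl (1RS,4S)-4-diazenyl-1,2,3-trimethylcyclohex-2-ene-1-carboxylate | COC(=O)C1(C)CC[C@H](N=N)C(C)=C1C | intermediate
11 | methyl (1RS,2R)-1,2,3-trimethylcyclohex-3-ene-1-carboxylate | COC(=O)C1(C)CCC=C(C)[C@H]1C | intermediate
12 | (1RS,2R)-1,2,3-trimethylcyclohex-3-ene-1-carboxylic acid | OC(=O)C1(C)CCC=C(C)[C@H]1C | intermediate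
13 | triisopropyl{[(1R,2R)-1,2,3-trimethylcyclohex-3-en-1-yl]ethynyl}silane | CC(C)[Si](C#C[C@]1(C)CCC=C(C)[C@H]1C)(C(C)C)C(C)C | intermediate
14 | (1R,2R)-1-ethynyl-1,2,3-trimethylcyclohex-3-ene | C#C[C@]1(C)CCC=C(C)[C@H]1C | intermediate
15 | 1-(2-hydroxy-3,4,5,6-tetramethoxyphenyl)ethan-1-one | CC(=O)c1c(O)c(OC)c(OC)c(OC)c1OC | starting material
16 | 1-(2-hydroxy-3,4,5,6-tetramethoxyphenyl)butane-1,3-dione | CC(=O)CC(=O)c1c(O)c(OC)c(OC)c(OC)c1OC | intermediate
17 | 5,6,7,8-tetramethoxy-2-methyl-4H-chromen-4-one | CC1=CC(=O)c2c(OC)c(OC)c(OC)c(OC)c2O1 | intermediate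
18 | 5-hydroxy-6,7,8-trimethoxy-2-methyl-4H-chromen-4-one | CC1=CC(=O)c2c(O)c(OC)c(OC)c(OC)c2O1 | intermediate
19 | 4,5-bis[(tert-butyldimethylsilyl)oxy]-6,7,8-trimethoxy-2-methylchromenylium trifluoromethanesulfonate | Cc1cc(O[Si](C)(C)C(C)(C)C)c2c(O[Si](C)(C)C(C)(C)C)c(OC)c(OC)c(OC)c2[o+]1.[O-]S(=O)(=O)C(F)(F)F | intermediate
20 | (2S)-4,5-bis[(tert-butyldimethylsilyl)oxy]-6,7,8-trimethoxy-2-methyl-2-{[(1R,2R)-1,2,3-trimethylcyclohex-3-en-1-yl]ethynyl}-2H-chromene | COc1c(O[Si](C)(C)C(C)(C)C)c2c(c(OC)c1OC)O[C@](C)(C#C[C@]1(C)CCC=C(C)[C@H]1C)C=C2O[Si](C)(C)C(C)(C)C | intermediate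
21 | (2S)-5-hydroxy-6,7,8-trimethoxy-2-methyl-2-{[(1R,2R)-1,2,3-trimethylcyclohex-3-en-1-yl]ethynyl}-2,3-dihydro-4H-chromen-4-one | COc1c(O)c2c(c(OC)c1OC)O[C@](C)(C#C[C@]1(C)CCC=C(C)[C@H]1C)CC2=O | intermediate
22 | (2R)-5-hydroxy-6,7,8-trimethoxy-2-methyl-2-{2-[(1S,2S)-1,2,3-trimethylcyclohex-3-en-1-yl]ethyl}-2,3-dihydro-4H-chromen-4-one | COc1c(O)c2c(c(OC)c1OC)O[C@](C)(CC[C@]1(C)CCC=C(C)[C@H]1C)CC2=O | intermediate
23 | (2R,4RS)-6,7,8-trimethoxy-2-methyl-2-{2-[(1S,2S)-1,2,3-trimethylcyclohex-3-en-1-yl]ethyl}-3,4-dihydro-2H-chromene-4,5-diol | COc1c(O)c2c(c(OC)c1OC)O[C@](C)(CC[C@]1(C)CCC=C(C)[C@H]1C)CC2O | intermediate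
24 | (2R)-6,7,8-trimethoxy-2-methyl-2-{2-[(1S,2S)-1,2,3-trimethylcyclohex-3-en-1-yl]ethyl}-2H-chromen-5-ol | COc1c(O)c2c(c(OC)c1OC)O[C@](C)(CC[C@]1(C)CCC=C(C)[C@H]1C)C=C2 | target

**Step count and risks**

Total steps: 11. Longest linear sequence: 9 (steps 1–6 and 9–11; steps 7–8 make the chromone separately).

Steps most likely to fail:

1. Step 9. Enantioface discrimination may erode, or the addition may stall, because a tert-alkyl acetylide has to attack a 2-methyl, electron-rich pyrylium. The fallback sets out from 18 and 14 and returns at 21. The pyrylium 19 is formed as before and treated with the lithium acetylide of 14 (n-BuLi, THF, −78 °C) without ligand, then with Bu4NF/AcOH. This should give 21 together with its C2 epimer, (2R)-5-hydroxy-6,7,8-trimethoxy-2-methyl-2-{[(1R,2R)-1,2,3-trimethylcyclohex-3-en-1-yl]ethynyl}-2,3-dihydro-4H-chromen-4-one F1. The two are diastereomers because the cyclohexene is enantiopure, and are separated by chromatography. F1 is equilibrated with DBU in MeCN at 60 °C through reversible oxa-Michael ring opening to 1-(2,6-dihydroxy-3,4,5-trimethoxyphenyl)-3-methyl-5-[(1R,2R)-1,2,3-trimethylcyclohex-3-en-1-yl]pent-2-en-4-yn-1-one F2 (whose two phenols are equivalent, so reclosure returns the same constitution) and is recycled.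

2. Step 5. The planar tertiary radical may be trapped with poor facial selectivity, or the unactivated tertiary carboxylate may be oxidised too slowly. The fallback sets out from 11 and returns at 14 without any radical at C1. The C1 epimers of 11 are separated by chromatography and methyl (1R,2R)-1,2,3-trimethylcyclohex-3-ene-1-carboxylate F3 is kept. LiAlH4 (Et2O, 0 °C) gives [(1R,2R)-1,2,3-trimethylcyclohex-3-en-1-yl]methanol F4, and Dess–Martin periodinane gives (1R,2R)-1,2,3-trimethylcyclohex-3-ene-1-carbaldehyde F5. Ohira–Bestmann homologation (dimethyl (1-diazo-2-oxopropyl)phosphonate, K2CO3, MeOH) then gives 14 with retention at C1. The cost is the loss of the other C1 epimer.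

3. Step 1. Self-coupling of the methylidene keto ester 4 with its own precursor 2 may outrun the crossed Michael addition. The fallback sets out from 3 and returns at 6, and from there at 7. A base-catalysed Michael addition (K2CO3 or Et3N, 23 °C) of 3 to purchased pent-1-en-3-one gives diketone 6 directly, which is cyclodehydrated with pyrrolidine/AcOH exactly as in the last stage of step 1. No new compound is made.

Further compounds

F1 | step 9 | (2R)-5-hydroxy-6,7,8-trimethoxy-2-methyl-2-{[(1R,2R)-1,2,3-trimethylcyclohex-3-en-1-yl]ethynyl}-2,3-dihydro-4H-chromen-4-one | COc1c(O)c2c(c(OC)c1OC)O[C@@](C)(C#C[C@]1(C)CCC=C(C)[C@H]1C)CC2=O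
F2 | step 9 | 1-(2,6-dihydroxy-3,4,5-trimethoxyphenyl)-3-methyl-5-[(1R,2R)-1,2,3-trimethylcyclohex-3-en-1-yl]pent-2-en-4-yn-1-one | COc1c(O)c(C(=O)C=C(C)C#C[C@]2(C)CCC=C(C)[C@H]2C)c(O)c(OC)c1OC
F3 | step 5 | methyl (1R,2R)-1,2,3-trimethylcyclohex-3-ene-1-carboxylate | COC(=O)[C@]1(C)CCC=C(C)[C@H]1C
F4 | step 5 | [(1R,2R)-1,2,3-trimethylcyclohex-3-en-1-yl]methanol | OC[C@]1(C)CCC=C(C)[C@H]1C
F5 | step 5 | (1R,2R)-1,2,3-trimethylcyclohex-3-ene-1-carbaldehyde | O=C[C@]1(C)CCC=C(C)[C@H]1C
F0 | step 1 | none | none
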